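**Assumption:** Prosogerin D (7-hydroxy-6-methoxy-2-(3,4,5-trimethoxyphenyl)-4H-chromen-4-one) has no stereocentres, so the "single enantiomer" requirement is moot and no stereocontrol is needed.

## Retrosynthetic overview

- The classical chalcone / Baker–Venkataraman route is avoided. Instead the pyranone ring (ring C) is built last, in one pot, by a Pd-catalysed three-component carbonylative annulation of an o-iodophenol (ring A), CO (which becomes C-4) and an aryl acetylene (C-2, C-3 and ring B).
- The final step is hydrogenolysis of the 7-O-benzyl ether.
- Ring A piece: 5-(benzyloxy)-2-iodo-4-methoxyphenol, from commercial O-benzylisovanillin by Dakin oxidation (CHO to OH) and then regioselective iodination.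
- Ring B piece: commercial 3,4,5-trimethoxyphenylacetylene.
- Ring order: A and B are purchased as arenes; ring C is formed in the key step.

## Route

**Step 1**
Reactants: **1**, 3-(benzyloxy)-4-methoxybenzaldehyde (O-benzylisovanillin)
Product: **2**, 3-(benzyloxy)-4-methoxyphenol
Conditions: mCPBA (1.3 equiv), CH2Cl2, 0 °C to rt; then K2CO3, MeOH, rt; dilute HCl work-up
Reagents that add atoms: mCPBA, OOC(=O)c1cccc(Cl)c1 (delivers the phenolic O; the CHO carbon is lost as formate)
Why: Dakin-type Baeyer–Villiger oxidation; the electron-rich aryl group (p-OMe) migrates to give the aryl formate, which is methanolysed to the phenol, and the benzyl and methyl ethers are inert.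

**Step 2**
Reactants: **2**, 3-(benzyloxy)-4-methoxyphenol
Product: **3**, 5-(benzyloxy)-2-iodo-4-methoxyphenol
Conditions: NIS (1.0 equiv), TsOH·H2O (10 mol %), MeCN, −10 to 0 °C, dark
Reagents that add atoms: N-iodosuccinimide, O=C1CCC(=O)N1I
Why: Electrophilic aromatic iodination; C-6 is ortho to OH and para to OBn, so it is the most activated and least hindered site, whereas C-2 is flanked by two oxygens and C-5 is activated only by the o-OMe.

**Step 3 (key step)**
Reactants: **3**, 5-(benzyloxy)-2-iodo-4-methoxyphenol; **4**, 5-ethynyl-1,2,3-trimethoxybenzene (3,4,5-trimethoxyphenylacetylene, 1.3 equiv)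
Product: **5**, 7-(benzyloxy)-6-methoxy-2-(3,4,5-trimethoxyphenyl)-4H-chromen-4-one
Conditions: PdCl2(dppf) (3 mol %), CO (20 bar), Et2NH (solvent), 120 °C, autoclave, 2–4 h; copper-free
Reagents that add atoms: carbon monoxide, [C-]#[O+] (becomes C-4 and its carbonyl O)
Why: Pd-catalysed carbonylative Sonogashira coupling / annulation (Kalinin–Torii type). Oxidative addition into Ar–I and CO insertion give an aroyl-Pd species that couples with the alkyne to an o-hydroxyaryl ynone. Et2NH adds to the ynone to give a β-aminoenone, and the phenol then displaces the amine by addition–elimination, which gives the 6-membered flavone and not the 5-exo aurone. CO pressure and the absence of copper suppress direct Sonogashira coupling to a benzofuran.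

**Step 4**
Reactants: **5**, 7-(benzyloxy)-6-methoxy-2-(3,4,5-trimethoxyphenyl)-4H-chromen-4-one
Product: **6**, Prosogerin D, 7-hydroxy-6-methoxy-2-(3,4,5-trimethoxyphenyl)-4H-chromen-4-one
Conditions: H2 (1 atm), 10 % Pd/C, THF–MeOH (1:1), rt, monitored by TLC and stopped at full conversion
Reagents that add atoms: none
Why: Catalytic hydrogenolysis of the benzyl aryl ether; the vinylogous-ester C2=C3 bond of the flavone and the four methyl ethers are not reduced under 1 atm H2 at rt.

## Compound list

1 | 3-(benzyloxy)-4-methoxybenzaldehyde | O=Cc1ccc(OC)c(OCc2ccccc2)c1 | starting material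
2 | 3-(benzyloxy)-4-methoxyphenol | Oc1ccc(OC)c(OCc2ccccc2)c1 | intermediate
3 | 5-(benzyloxy)-2-iodo-4-methoxyphenol | Oc1cc(OCc2ccccc2)c(OC)cc1I | intermediate
4 | 5-ethynyl-1,2,3-trimethoxybenzene | C#Cc1cc(OC)c(OC)c(OC)c1 | starting material
5 | 7-(benzyloxy)-6-methoxy-2-(3,4,5-trimethoxyphenyl)-4H-chromen-4-one | COc1cc2c(=O)cc(-c3cc(OC)c(OC)c(OC)c3)oc2cc1OCc1ccccc1 | intermediate
6 | Prosogerin D | COc1cc2c(=O)cc(-c3cc(OC)c(OC)c(OC)c3)oc2cc1O | target

## Summary

**Total steps:** 4. **Longest linear sequence:** 4 (1 → 2 → 3 → 5 → 6; alkyne 4 is purchased and enters at Step 3).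

**Steps most likely to fail, with fallbacks:**

1. **Step 3 (carbonylative annulation).** Risks are Et2NH aminocarbonylation to the diethylamide, non-carbonylative coupling to a 2-arylbenzofuran, aurone formation, and slow oxidative addition of the electron-rich iodide. Fallback: abandon the three-component step. Fries-type C-acetylation of phenol 2 (AcOH, BF3·OEt2) gives 4-(benzyloxy)-2-hydroxy-5-methoxyacetophenone; Claisen–Schmidt condensation with 3,4,5-trimethoxybenzaldehyde gives the chalcone; I2/DMSO oxidative cyclisation gives 5.

2. **Step 2 (iodination of the electron-rich phenol).** Risks are di-iodination at C-2 and oxidation to quinone-type products. Fallback: reverse the order. Iodinate aldehyde 1 first (I2, AgOCOCF3, CH2Cl2), where the deactivating CHO tempers reactivity and directs to C-6 para to OBn, giving 5-(benzyloxy)-2-iodo-4-methoxybenzaldehyde. Dakin oxidation of that iodo-aldehyde then gives 3.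

3. **Step 4 (debenzylation).** Risks are over-reduction of C2=C3 to the flavanone and poor solubility of 5. Fallback: change the protecting-group strategy. Start from isovanillin and MOMCl to carry a 7-O-MOM ether through the same sequence, and unmask it with HCl/MeOH with no reductive step. Alternatively, cleave the benzyl ether of 5 non-reductively with BCl3/pentamethylbenzene at −78 °C.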